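(The numbers in the tables are simulated for substances that don't exist; the scatter is artificial.)

If solid substrate still stands at 50.2 % of its charge in the dusk run and the readings have stopped moving, solid has not ended that run, so I look to the reagent.

| flask | solid substrate | reagent | remark | time |
|---|---|---|---|---|
| dusk | 0.34 M | 0.36 M | run made earlier |  |
| dawn | 0.53 M | 0.36 M | run made earlier |  |
| summer | 0.24 M | 0.18 M | run made earlier |  |
| flask | 0.24 M | 0.360 M |  | 15 d |

| run | time / d | solid substrate / % | target / % |
|---|---|---|---|
| dusk | 1.25 | 52.8 | 15.8 |
| dusk | 2.50 | 50.8 | 15.7 |
| dusk | 4.00 | 49.4 | 14.7 |
| dusk | 8.00 | 49.8 | 15.0 |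
| dusk | 15.0 | 50.2 | 15.3 |
| dawn | 3.00 | 68.9 | 10.0 |
| dawn | 6.00 | 67.8 | 9.6 |
| dawn | 10.0 | 68.3 | 9.4 |
| dawn | 12.0 | 67.5 | 10.2 |
| dawn | 15.0 | 67.5 | 8.7 |
| summer | 3.00 | 39.8 | 12.5 |
| summer | 6.00 | 37.0 | 12.7 |
| summer | 10.0 | 36.8 | 11.0 |
| summer | 12.0 | 38.7 | 11.0 |
| summer | 15.0 | 38.8 | 11.6 |

(readings scatter by 1 percentage point)

- which holds at 15 d: what has brought the reaction to rest, or that it has not come to rest (for what has run out or reacted, a solid counts together with what of it has only dissolved) (all of the solid substrate has reacted / the reagent has run out first / it is still moving)
- part of the solid substrate that has turned into other species by 15 d (what has only dissolved does not count)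
- amount of target at 15 d, in percent of the solid substrate charged

- given per volume of solution although it is solid: solid substrate
- the numbers in the tables scatter with a standard deviation of 1 percentage point
- at the start none of the solid substrate is in solution
- what has only dissolved of solid substrate counts as not reacted
- the reaction counts as stopped when no species that holds the solid substrate changes by six tenths of a point or more over the second half of the time

The dusk and dawn runs share [reagent] = 0.36 M and end at [target] = 0.0520 M and 0.0461 M, although their solid charges differ, while summer, with 0.18 M, ends at 0.0278 M. So I read the reagent as the limiting reagent. The mean of target over reagent in these last readings is 14.2 %, and this is what I carry: the target share, the part of the charged reagent that ends as target.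

My first answer for the flask assumes that solid remains: [target] = 0.0513 M, or 21.4 % of the charge. Now I put that back in. The dusk balance leaves 0.117 M that is neither solid nor target, and summer, with different charges of both solid and reagent, leaves 0.119 M, so I book this as dissolved substrate. The flask then needs 0.169 M of solid, less than the 0.24 M charged, so about 29.6 % stays solid and the first answer stands, with conversion equal to target.

The forecast says that the reagent has run out first, with conversion 21 % and target 21.2 %, holding that “Target therefore scales with reagent”.

In the flask the reagent has run out first, with 0 % of the reagent left, conversion 21.2 % and target 21.2 %.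

    solid substrate ⇌ dissolved substrate, rate k1*(cs1 - [dissolved substrate]) while solid is left; crystals form when [dissolved substrate] > cs1 (solubility = 0.120 M, k = 0.0900 h⁻¹)
    dissolved substrate + reagent → target (k = 1.00 M⁻¹ h⁻¹)
    reagent → side product (k = 0.160 h⁻¹)

At 0.149 d the flask's reagent goes to side product 7.0 times as fast as to target. By 1.50 d target already stands at 21.2 %, with 0.0252 % of the reagent left.

In the neighbour flask with 0.14 M of solid substrate and the reagent charge held, the target share gives 36.6 % of that charge, and the need of 0.169 M exceeds that charge, so I expect no solid left. Computed, that flask holds target 36.3 %, solid substrate 0 % and dissolved substrate 63.7 %.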